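(The data stem from a simulated flask with constants of no real substance; noise was put on by code.)

What share of side product plus target is side product when 0.30 M of substrate stands for 6.0 d, twice the spring charge, and does the charge matter at all?

- spring: substrate 0.15 M; run made earlier
- flask: substrate 0.30 M; time 6.0 d

spring run (percent of the substrate charged)

| time / h | side product / % | target / % | substrate / % |
|---|---|---|---|
| 6.00 | 22.8 | 71.5 | 1.7 |
| 12.0 | 23.7 | 75.0 | 0 |
| 20.0 | 23.7 | 74.9 | 0.5 |
| 25.0 | 23.0 | 74.8 | 0.2 |
| 30.0 | 23.8 | 76.0 | 0.4 |
| 40.0 | 24.5 | 75.5 | 0 |

(readings scatter by 0.5 percentage points)

- steps thought possible: substrate <-> intermediate; substrate <-> dormant form; substrate -> side product; substrate -> target; intermediate -> target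

- share of side product in side product plus target at 6.0 min
- share of side product in side product plus target at 4.0 h
- share of side product in side product plus target at 6.0 d
- which of side product and target there is more of at 6.0 d

From 12.0 h to 40.0 h the spring readings stay flat within their scatter with substrate near zero, so I pool them. Summed, side product stands to target at 0.316. That gives 24.0%, the branching share (the selectivity), meaning side product over side product plus target on the plateau.

Two chemists dispute what this reading is worth at the new charge. The first holds that both products form at rates proportional to the substrate concentration, so the concentration cancels in their ratio and the flask keeps this share. The second holds that side product forms with the square of the substrate concentration, so the odds grow with the charge to about 0.631, and the share climbs to about 38.7%. The spring run has one charge, so it offers no comparison between charges.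

The forecast takes the first side: 26% at 6.0 min, 24.5% at 4.0 h, 24% at 6.0 d, with target ahead. It writes that “doubling the concentration should leave the final share near 24%, though the orders are untested”.

The flask gives 25.5% at 6.0 min, 24.4% at 4.0 h and 23.7% at 6.0 d, with target ahead at 76.3% against 23.7%.

    substrate ⇌ intermediate (K = 0.807, k = 0.0642 h⁻¹)
    substrate ⇌ dormant form (K = 0.390, k = 0.0159 h⁻¹)
    substrate → side product (k = 0.163 h⁻¹)
    substrate → target (k = 0.476 h⁻¹)
    intermediate → target (k = 0.252 h⁻¹)

The steps in the scheme are first order, so the first chemist wins: the flask's 23.7% lies close to the spring reading of the branching share, 24.0%, and the second's 38.7% stands higher than the flask. The second view keeps the spring charge, where it reproduces the plateau it was scaled from. Target leads because of the direct step from substrate to target: the run without that step moves the share at 6.0 d from 23.7% to 77.0%. At 0.51 M of substrate, the neighbour flask ends at 23.7%, again close to the spring reading of 24.0%.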